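## The problem

The target is a cis-fused bicyclo[5.3.0]decane. The seven-membered ring is numbered C1 (anisoyloxy carbon), C2, C3 (methyl-bearing fusion carbon), C7 (hydroxyl-bearing fusion carbon), C8, C9, C10 (methyl carbinol); the five-membered ring is C3, C4, C5, C6 (isopropyl carbon), C7. Reading the SMILES, the C3 methyl, C7 hydroxyl, C6 isopropyl and C1 ester oxygen lie on one face (β) and the C10 hydroxyl on the other (α); the absolute configuration is (1R,3R,6R,7S,10R). The hardest part of the skeleton is the C3–C7 bond, which joins two fully substituted carbons that must carry methyl and oxygen cis. C6 can come from the chiral pool and sits next to C7, so it can steer a reagent to the opposite face of a cyclopentene and thereby set C3 and C7. The C7 hydroxyl is then the only group that can reach across the seven-membered ring to C1 and C10, whose trans diol pattern is that of an epoxide opened with inversion. Two tertiary alcohols rule out strong acid. The C7 oxygen is β to any carbonyl at C2 or C8 and must stay protected while such a carbonyl exists, or retro-aldol cleavage follows. The anisate will not survive hydride or strong base and has to come last. The C3–C7 bond with cis methyl and oxygen, flanked by C2 and C8, is the pattern of a ketene (2+2) adduct of a cyclopentanone enol ether; a C9–C10–C1 chain on C8 can then be inserted between C8 and C2 by radical ring expansion.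

## Retrosynthesis

Target 28 is cut at the ester C–O bond to triol 26 and 4-methoxybenzoyl chloride 27. Only the C1 hydroxyl of 26 is secondary, so no protecting group is needed, and placing this step last keeps the ester away from hydride and base.

Triol 26 is cut at the C10–OH bond to the 1β,10β-epoxide 25 and water, and 25 goes back to alkene 24. Dihydroxylation would give a cis diol. An α-epoxide would need attack at the hindered secondary C1 and would invite the C7 oxygen to bridge to C10. Acid opening of the β-epoxide at the tertiary C10 with inversion gives exactly C1 β-OH and C10 α-OH. The forward reactions must deliver the epoxide oxygen on the face of the C7 hydroxyl and then open it without ionising fully.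

Alkene 24 goes back through silyl ether 23, acetate 22 and alcohol 21 to enone 20; the cut is the C2–H bond, made by hydride substitution of an allylic oxygen. The C2 oxygen is the price of the key step. A 1,3-transposition through the epoxy ketone was weighed here. It would leave C1=C2 next to the C10 carbinol, and hydroxyl-directed epoxidation followed by hydride opening would put the C1 oxygen cis to the C10 hydroxyl, which is the wrong diol. Removing the C2 oxygen while keeping the C1=C10 alkene avoids this.

Enone 20 goes back to ketone 18 by dehydrogenation across C1–C10. C3 is quaternary, so 18 has one enolate only, and the unsaturation removes the uncontrolled C10 centre of 18.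

Ketone 18 is disconnected at C1–C2 with re-formation of C2–C8, giving iodide 17, a fused cyclobutanone with a three-carbon iodoalkyl arm on C8. The precursor is much simpler: a bicyclo[3.2.0]heptanone whose three ring stereocentres are already those of the target. The forward reaction must run as a radical chain at low stannane concentration and must break the right bond of the intermediate alkoxy radical.

Iodide 17 comes from chloride 16 by halide exchange, and 16 from cyclobutanone 13 and 1-bromo-3-chloro-2-methylpropane 14 by enolate alkylation (bond C8–C9). Only C8 of 13 can be deprotonated. Racemic 14 suffices because C10 is later flattened.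

Cyclobutanone 13 comes from dichloride 11, and 11 is cut at C2–C3 and C7–C8 to silyl enol ether 8 and dichloroketene 10, made from trichloroacetyl chloride 9. This cut forms both fusion centres at once under control of C6. The forward reaction needs the ketene to approach anti to the isopropyl group.

Silyl enol ether 8 goes back to enol formate 6, enal 5, keto aldehyde 4, (S)-p-menth-1-ene 2 and (S)-limonene 1. Direct enolisation of 2-isopropyl-5-methylcyclopentanone would give two regioisomers and would racemise C6. The enol formate fixes the double bond between the future C7 and C3 and never makes C6 part of an enolate.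

## Roads not taken

Alternative 1: The cut is the C6–C7 bond. An achiral 2-methyl-2-(4-methylpent-3-enyl)cycloheptane-1,3-dione A1 would undergo a desymmetrising carbonyl-ene reaction under a chiral Lewis acid: one of the two enantiotopic ketones is activated, the trisubstituted alkene bonds through C6 and a methyl hydrogen is transferred, giving the cis-fused hydroxy ketone A2 with a C6 isopropenyl group. Its merit is real: three stereocentres (C3, C6, C7) arise catalytically in one step from an achiral precursor, and the bicycle is reached in fewer steps than in the chosen plan, without the chiral pool. Its weak points are that ketones are poor enophiles toward trisubstituted alkenes, and that one catalyst must select the enantiotopic carbonyl and fix the relative configuration at C6 at the same time. In addition, A2 carries neither the C10 methyl nor any function at C10 or C1. Everything on the seven-membered ring would have to be built outward from a C2 ketone, so the end game is longer than from 18. Against the shorter entry, the chosen plan sets substrate-controlled fusion stereochemistry from a defined C6 and a complete carbon skeleton at the key step.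

Alternative 2: The cuts are C7–C8 and C9–C10. Rh2(OAc)4 would convert diazo dione A3 into a carbenoid at C10, which the cyclopentanone oxygen captures to give a six-membered carbonyl ylide spanning C7, oxygen and C10. Cycloaddition with ethynyl p-tolyl sulfone A4 closes the seven-membered carbocycle as the oxygen-bridged cycloheptenone A5. This road is better than the chosen one in oxidation pattern: A5 already has oxygen at C1, C7 and C10, whereas the chosen plan must move oxygen from C2. The decisive weakness is stereochemical. The ether bridge holds the C10 oxygen on the face of the C7 oxygen, while the target has them on opposite faces, so the C10–O bond would have to be broken and remade with inversion. The dipolarophile must also approach anti to the C6 isopropyl group across a planar ylide. The sulfone and the C8=C9 alkene must be removed, and A3 needs its own stereocontrolled construction of quaternary C3. The chosen plan sets against the better oxidation pattern a C10 centre that is never locked in the wrong configuration.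

Alternative 3: The cut is the transannular C3–C7 bond. SmI2 would reduce the cyclodec-2-ene-1,7-dione A6 to a C7 ketyl that adds 5-exo to enone carbon C3 and divides the ten-membered ring into the hydroxy ketone A7. Here the end game is clearly better than in the chosen plan: A7 has its ketone at C1 and its methyl at C10, the two carbons that need oxygen, so α-hydroxylation, reduction and acylation would finish the synthesis. The weak points lie before and in the key step. A6 is a functionalised ten-membered ring with one stereocentre and a defined enone geometry, and is costly to make. The cyclisation must set C3 and C7 cis and on the correct face relative to C6 through a medium-ring conformation that cannot be predicted with confidence, and pinacol coupling and simple reduction compete. The chosen plan accepts a longer end game in exchange for a short, reliable entry to the bicycle in which C6 controls the fusion centres directly.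

Key step: step 10

Remark on the chemistry: locants C1–C10 in the names of compounds 18–26 are those defined under "The problem", not von Baeyer locants. The C7 oxygen is carried as a triethylsilyl ether, because loss of a trimethylsilyl group from a 3-siloxycyclobutanone would start retro-aldol ring opening. Racemic 14 is used.

## Route

Step 1
Reactants: 1 (S)-(−)-limonene
Product: 2 (S)-p-menth-1-ene [(4S)-4-isopropyl-1-methylcyclohex-1-ene]
Conditions: H2 (1 atm), RhCl(PPh3)3 (2 mol %), benzene–EtOH, rt
Reagents that add atoms: none
Why: Homogeneous hydrogenation with RhCl(PPh3)3 reduces the unhindered 1,1-disubstituted alkene much faster than the trisubstituted ring alkene; the stereocentre is not touched.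

Step 2
Reactants: 2 (S)-p-menth-1-ene
Product: 4 (S)-3-isopropyl-6-oxoheptanal, via ozonide 3 (not isolated)
Conditions: O3, CH2Cl2, −78 °C; then Me2S, −78 °C → rt
Reagents that add atoms: ozone, O=[O+][O-]
Why: Ozonolysis with reductive work-up cleaves the only alkene to the methyl ketone and the aldehyde; the stereocentre is not α to either carbonyl and cannot epimerise.

Step 3
Reactants: 4 (S)-3-isopropyl-6-oxoheptanal
Product: 5 (R)-5-isopropyl-2-methylcyclopent-1-ene-1-carbaldehyde
Conditions: piperidine, AcOH, benzene, reflux (water separator)
Reagents that add atoms: none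
Why: Amine-catalysed intramolecular aldol condensation: the enamine of the aldehyde attacks the methyl ketone (5-exo) and dehydration gives the tetrasubstituted enal, the known course for this keto aldehyde under amine–acid catalysis; the isopropyl centre is not acidified.

Step 4
Reactants: 5 (R)-5-isopropyl-2-methylcyclopent-1-ene-1-carbaldehyde
Product: 6 (R)-5-isopropyl-2-methylcyclopent-1-en-1-yl formate
Conditions: mCPBA (1.05 equiv), NaHCO3, CH2Cl2, 0 °C
Reagents that add atoms: 3-chloroperoxybenzoic acid, OOC(=O)c1cccc(Cl)c1
Why: Baeyer–Villiger oxidation of an α,β-unsaturated aldehyde: the electron-rich alkenyl group migrates in preference to hydrogen, while conjugation with the formyl group slows epoxidation; the buffer protects the enol formate, which fixes the double bond between the future C7 and C3.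

Step 5
Reactants: 6 (R)-5-isopropyl-2-methylcyclopent-1-en-1-yl formate
Product: 8 (R)-triethyl[(5-isopropyl-2-methylcyclopent-1-en-1-yl)oxy]silane, via lithium enolate 7 (not isolated)
Conditions: MeLi (2.2 equiv), THF, −78 → 0 °C; then Et3SiCl (2.5 equiv), Et3N, −78 °C → rt
Reagents that add atoms: chlorotriethylsilane, CC[Si](Cl)(CC)CC
Why: Cleavage of an enol ester with MeLi releases the tetrasubstituted lithium enolate regiospecifically, with no proton source for equilibration, and O-silylation fixes it; C6 is never part of an enolate and keeps its configuration.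

Step 6
Reactants: 8 (R)-triethyl[(5-isopropyl-2-methylcyclopent-1-en-1-yl)oxy]silane; 9 trichloroacetyl chloride
Product: 11 (1S,2R,5S)-7,7-dichloro-2-isopropyl-5-methyl-1-(triethylsilyloxy)bicyclo[3.2.0]heptan-6-one, via dichloroketene 10 (not isolated)
Conditions: Zn(Cu), POCl3, Et2O, rt (slow addition of 9)
Reagents that add atoms: none
Why: Thermal (2+2) cycloaddition of dichloroketene to an electron-rich silyl enol ether; the ketene carbonyl carbon bonds to the nucleophilic methyl-bearing carbon and CCl2 to the oxygen-bearing carbon, and approach anti to the allylic isopropyl group sets both quaternary centres, leaving methyl, silyloxy and isopropyl on one face; POCl3 ties up ZnCl2.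

Step 7
Reactants: 11 (1S,2R,5S)-7,7-dichloro-2-isopropyl-5-methyl-1-(triethylsilyloxy)bicyclo[3.2.0]heptan-6-one
Product: 13 (1S,2R,5S)-2-isopropyl-5-methyl-1-(triethylsilyloxy)bicyclo[3.2.0]heptan-6-one, via monochloro ketone 12 (not isolated)
Conditions: Bu3SnH (2.3 equiv), AIBN (cat.), benzene, 80 °C
Reagents that add atoms: none
Why: Radical chain hydrodechlorination of an α,α-dichloro ketone under neutral conditions; acidic zinc reduction is avoided because loss of the silyl group would start retro-aldol opening of the 3-siloxycyclobutanone.

Step 8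
Reactants: 13 (1S,2R,5S)-2-isopropyl-5-methyl-1-(triethylsilyloxy)bicyclo[3.2.0]heptan-6-one; 14 1-bromo-3-chloro-2-methylpropane
Product: 16 7-(3-chloro-2-methylpropyl)-2-isopropyl-5-methyl-1-(triethylsilyloxy)bicyclo[3.2.0]heptan-6-one (ring centres as in 13; mixture at C7 and in the side chain), via lithium enolate 15 (not isolated)
Conditions: LiN(iPr)2 (1.1 equiv), THF, −78 °C; then 14 (3 equiv), HMPA, −78 → −20 °C
Reagents that add atoms: none
Why: Alkylation of the only possible ketone enolate (the other α-carbon is quaternary) by a primary bromide, which reacts in preference to the chloride; HMPA activates the lithium enolate toward the β-branched electrophile, and both new centres are removed later.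

Step 9
Reactants: 16 7-(3-chloro-2-methylpropyl)-2-isopropyl-5-methyl-1-(triethylsilyloxy)bicyclo[3.2.0]heptan-6-one
Product: 17 7-(3-iodo-2-methylpropyl)-2-isopropyl-5-methyl-1-(triethylsilyloxy)bicyclo[3.2.0]heptan-6-one (ring centres as in 13; mixture at C7 and in the side chain)
Conditions: NaI (10 equiv), butan-2-one, reflux
Reagents that add atoms: sodium iodide, [Na+].[I-]
Why: Finkelstein exchange of the primary chloride, driven by precipitation of NaCl under neutral conditions that leave the siloxycyclobutanone intact.

Step 10
Reactants: 17 7-(3-iodo-2-methylpropyl)-2-isopropyl-5-methyl-1-(triethylsilyloxy)bicyclo[3.2.0]heptan-6-one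
Product: 18 cis-fused 6-isopropyl-3,10-dimethyl-7-(triethylsilyloxy)bicyclo[5.3.0]decan-2-one (C3 methyl / C7 silyloxy / C6 isopropyl all β; C10 epimers)
Conditions: Bu3SnH (1.3 equiv, syringe pump, 8 h), AIBN (cat.), benzene (0.005 M), 80 °C
Reagents that add atoms: none
Why: Bu3Sn• abstracts iodine from 17 and the primary C1 radical adds to the strained cyclobutanone carbonyl C2 (5-exo-trig closure to a bicyclo[3.2.0]heptan-1-oxyl radical), after which β-scission of the C2–C8 bond restores the carbonyl and leaves a C8 radical that the stannane reduces; this is the Dowd–Beckwith ring expansion in its three-carbon cyclobutanone form. The seven-membered ring is therefore closed not by a direct 7-endo attack but by 5-exo addition followed by cleavage of the bond shared by the four- and five-membered rings. No stereocentre is formed: C3, C6 and C7 are spectators, C8 becomes a methylene and C10 stays a mixture that step 11 removes. Two selectivities are needed. Cyclisation must outrun hydrogen transfer to the C1 radical, which slow addition of the stannane at high dilution secures, helped by the reactivity of a cyclobutanone carbonyl and the irreversible strain-releasing fragmentation. The alkoxy radical must break C2–C8 and not C2–C3 or C2–C1; C2–C8 is the fusion bond whose cleavage unloads both small rings at once and lets the carbonyl flatten in a seven-membered ring, whereas C2–C3 cleavage would leave a cyclopentanone and C2–C1 cleavage only reverses the addition. The C2–C3 path gains from the tertiary C3 radical, which is why this step heads the list of risks.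

Step 11
Reactants: 18 cis-fused 6-isopropyl-3,10-dimethyl-7-(triethylsilyloxy)bicyclo[5.3.0]decan-2-one
Product: 20 6-isopropyl-3,10-dimethyl-7-(triethylsilyloxy)bicyclo[5.3.0]dec-1(10)-en-2-one, via trimethylsilyl enol ether 19 (not isolated)
Conditions: LiN(iPr)2, THF, −78 °C; Me3SiCl; then Pd(OAc)2 (1.1 equiv), MeCN, rt
Reagents that add atoms: none
Why: Saegusa–Ito oxidation: C3 is quaternary, so enolisation is possible only toward C1, and β-hydride elimination from the palladium enolate takes the C10 hydrogen; both C10 epimers give the same enone.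

Step 12
Reactants: 20 6-isopropyl-3,10-dimethyl-7-(triethylsilyloxy)bicyclo[5.3.0]dec-1(10)-en-2-one
Product: 21 6-isopropyl-3,10-dimethyl-7-(triethylsilyloxy)bicyclo[5.3.0]dec-1(10)-en-2-ol (C2 epimers)
Conditions: NaBH4, CeCl3·7H2O, MeOH, 0 °C
Reagents that add atoms: none
Why: Luche reduction gives clean 1,2-addition to the β,β-disubstituted enone; the C2 configuration is irrelevant because C2 ends as a methylene.

Step 13
Reactants: 21 6-isopropyl-3,10-dimethyl-7-(triethylsilyloxy)bicyclo[5.3.0]dec-1(10)-en-2-ol
Product: 22 6-isopropyl-3,10-dimethyl-7-(triethylsilyloxy)bicyclo[5.3.0]dec-1(10)-en-2-yl acetate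
Conditions: Ac2O, pyridine, DMAP (cat.), CH2Cl2, rt
Reagents that add atoms: acetic anhydride, CC(=O)OC(C)=O
Why: DMAP-catalysed acetylation turns the hindered allylic alcohol into a leaving group for palladium; the tertiary silyl ether is inert.

Step 14
Reactants: 22 6-isopropyl-3,10-dimethyl-7-(triethylsilyloxy)bicyclo[5.3.0]dec-1(10)-en-2-yl acetate
Product: 23 6-isopropyl-3,10-dimethyl-7-(triethylsilyloxy)bicyclo[5.3.0]dec-1(10)-ene
Conditions: Pd(PPh3)4 (5 mol %), LiBHEt3 (2 equiv), THF, 0 °C → rt
Reagents that add atoms: none
Why: Palladium-catalysed allylic substitution by hydride: zerovalent palladium ionises the acetate to a π-allyl complex spanning C2–C1–C10, and hydride is delivered to the less substituted terminus C2, which keeps the trisubstituted C1=C10 alkene.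

Step 15
Reactants: 23 6-isopropyl-3,10-dimethyl-7-(triethylsilyloxy)bicyclo[5.3.0]dec-1(10)-ene
Product: 24 6-isopropyl-3,10-dimethylbicyclo[5.3.0]dec-1(10)-en-7-ol (C3 methyl / C7 hydroxyl / C6 isopropyl all β)
Conditions: Bu4NF, THF, rt → 50 °C
Reagents that add atoms: none
Why: Fluoride cleavage of the Si–O bond; no carbonyl remains, so the free tertiary alcohol can no longer undergo retro-aldol cleavage.

Step 16
Reactants: 24 6-isopropyl-3,10-dimethylbicyclo[5.3.0]dec-1(10)-en-7-ol
Product: 25 1β,10β-epoxy-6-isopropyl-3,10-dimethylbicyclo[5.3.0]decan-7-ol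
Conditions: VO(acac)2 (5 mol %), tBuOOH (1.5 equiv, in decane), CH2Cl2, 0 °C → rt
Reagents that add atoms: tert-butyl hydroperoxide, CC(C)(C)OO
Why: Hydroxyl-directed epoxidation: the vanadium alkoxide of the axial C7 hydroxyl, 1,4 across the ring from C10, delivers the peroxide oxygen to its own face, so both new C–O bonds (C1, C10) are β; an oxygen on that face cannot be displaced from behind by the C7 hydroxyl, so the epoxide should persist.

Step 17
Reactants: 25 1β,10β-epoxy-6-isopropyl-3,10-dimethylbicyclo[5.3.0]decan-7-ol
Product: 26 (1R,3R,6R,7S,10R)-6-isopropyl-3,10-dimethylbicyclo[5.3.0]decane-1,7,10-triol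
Conditions: HClO4 (cat.), THF–H2O (3:1), 0 °C
Reagents that add atoms: water, O
Why: Acid-catalysed hydrolysis of a trisubstituted epoxide: water attacks the tertiary C10 from the α-face with inversion while the C1–O bond keeps its β configuration, which gives the trans diol of the target.

Step 18
Reactants: 26 (1R,3R,6R,7S,10R)-6-isopropyl-3,10-dimethylbicyclo[5.3.0]decane-1,7,10-triol; 27 4-methoxybenzoyl chloride
Product: 28 (1R,3aR,5R,6R,8aS)-6,8a-dihydroxy-3a,6-dimethyl-1-(propan-2-yl)decahydroazulen-5-yl 4-methoxybenzoate (CNP0244624.1)
Conditions: pyridine, DMAP (cat.), CH2Cl2, 0 °C → rt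
Reagents that add atoms: none
Why: Nucleophile-catalysed acylation: only the secondary C1 hydroxyl reacts, since the two tertiary alcohols are inert under these conditions.

## Compound list

1 | (S)-(−)-limonene | CC1=CC[C@H](CC1)C(C)=C | starting material
2 | (S)-p-menth-1-ene | CC1=CC[C@H](CC1)C(C)C | intermediate
3 | ozonide of 2 (1,2,4-trioxolane, formed in the flask) | CC12OOC(O1)C[C@H](CC2)C(C)C | intermediate
4 | (S)-3-isopropyl-6-oxoheptanal | O=CC[C@H](CCC(C)=O)C(C)C | intermediate
5 | (R)-5-isopropyl-2-methylcyclopent-1-ene-1-carbaldehyde | O=CC1=C(C)CC[C@@H]1C(C)C | intermediate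
6 | (R)-5-isopropyl-2-methylcyclopent-1-en-1-yl formate | O=COC1=C(C)CC[C@@H]1C(C)C | intermediate
7 | lithium (R)-5-isopropyl-2-methylcyclopent-1-en-1-olate (formed in the flask) | [Li]OC1=C(C)CC[C@@H]1C(C)C | intermediate
8 | (R)-triethyl[(5-isopropyl-2-methylcyclopent-1-en-1-yl)oxy]silane | CC[Si](CC)(CC)OC1=C(C)CC[C@@H]1C(C)C | intermediate
9 | trichloroacetyl chloride | ClC(Cl)(Cl)C(Cl)=O | starting material
10 | dichloroketene (formed in the flask) | ClC(Cl)=C=O | intermediate
11 | (1S,2R,5S)-7,7-dichloro-2-isopropyl-5-methyl-1-(triethylsilyloxy)bicyclo[3.2.0]heptan-6-one; silyloxy, methyl and isopropyl on one face | ClC1(Cl)C(=O)[C@@]2(C)CC[C@H](C(C)C)[C@@]12O[Si](CC)(CC)CC | intermediate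
12 | 7-chloro-2-isopropyl-5-methyl-1-(triethylsilyloxy)bicyclo[3.2.0]heptan-6-one (formed in the flask; C7 epimers) | ClC1C(=O)[C@@]2(C)CC[C@H](C(C)C)[C@@]12O[Si](CC)(CC)CC | intermediate
13 | (1S,2R,5S)-2-isopropyl-5-methyl-1-(triethylsilyloxy)bicyclo[3.2.0]heptan-6-one | C1C(=O)[C@@]2(C)CC[C@H](C(C)C)[C@@]12O[Si](CC)(CC)CC | intermediate
14 | 1-bromo-3-chloro-2-methylpropane (racemic) | CC(CCl)CBr | starting material
15 | lithium enolate of 13 (formed in the flask) | C1=C(O[Li])[C@@]2(C)CC[C@H](C(C)C)[C@@]12O[Si](CC)(CC)CC | intermediate
16 | 7-(3-chloro-2-methylpropyl)-2-isopropyl-5-methyl-1-(triethylsilyloxy)bicyclo[3.2.0]heptan-6-one; ring centres as in 13, mixture at C7 and in the side chain | ClCC(C)CC1C(=O)[C@@]2(C)CC[C@H](C(C)C)[C@@]12O[Si](CC)(CC)CC | intermediate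
17 | 7-(3-iodo-2-methylpropyl)-2-isopropyl-5-methyl-1-(triethylsilyloxy)bicyclo[3.2.0]heptan-6-one; ring centres as in 13, mixture at C7 and in the side chain | ICC(C)CC1C(=O)[C@@]2(C)CC[C@H](C(C)C)[C@@]12O[Si](CC)(CC)CC | intermediate
18 | cis-fused 6-isopropyl-3,10-dimethyl-7-(triethylsilyloxy)bicyclo[5.3.0]decan-2-one; C3 methyl, C7 silyloxy, C6 isopropyl β; C10 epimers | CC1CC(=O)[C@@]2(C)CC[C@H](C(C)C)[C@@]2(O[Si](CC)(CC)CC)CC1 | intermediate
19 | 2-trimethylsilyl enol ether of 18 (C1=C2; formed in the flask) | CC1C=C(O[Si](C)(C)C)[C@@]2(C)CC[C@H](C(C)C)[C@@]2(O[Si](CC)(CC)CC)CC1 | intermediate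
20 | 6-isopropyl-3,10-dimethyl-7-(triethylsilyloxy)bicyclo[5.3.0]dec-1(10)-en-2-one | CC1=CC(=O)[C@@]2(C)CC[C@H](C(C)C)[C@@]2(O[Si](CC)(CC)CC)CC1 | intermediate
21 | 6-isopropyl-3,10-dimethyl-7-(triethylsilyloxy)bicyclo[5.3.0]dec-1(10)-en-2-ol (C2 epimers) | CC1=CC(O)[C@@]2(C)CC[C@H](C(C)C)[C@@]2(O[Si](CC)(CC)CC)CC1 | intermediate
22 | 6-isopropyl-3,10-dimethyl-7-(triethylsilyloxy)bicyclo[5.3.0]dec-1(10)-en-2-yl acetate (C2 epimers) | CC1=CC(OC(C)=O)[C@@]2(C)CC[C@H](C(C)C)[C@@]2(O[Si](CC)(CC)CC)CC1 | intermediate
23 | 6-isopropyl-3,10-dimethyl-7-(triethylsilyloxy)bicyclo[5.3.0]dec-1(10)-ene | CC1=CC[C@@]2(C)CC[C@H](C(C)C)[C@@]2(O[Si](CC)(CC)CC)CC1 | intermediate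
24 | 6-isopropyl-3,10-dimethylbicyclo[5.3.0]dec-1(10)-en-7-ol; C3 methyl, C7 hydroxyl, C6 isopropyl β | CC1=CC[C@@]2(C)CC[C@H](C(C)C)[C@@]2(O)CC1 | intermediate
25 | 1β,10β-epoxy-6-isopropyl-3,10-dimethylbicyclo[5.3.0]decan-7-ol; epoxide on the face of the C7 hydroxyl | O1[C@@H]2C[C@@]3(C)CC[C@H](C(C)C)[C@@]3(O)CC[C@]12C | intermediate
26 | (1R,3R,6R,7S,10R)-6-isopropyl-3,10-dimethylbicyclo[5.3.0]decane-1,7,10-triol; C1 and C7 hydroxyls β, C10 hydroxyl α | O[C@@H]1C[C@@]2(C)CC[C@H](C(C)C)[C@@]2(O)CC[C@@]1(C)O | intermediate
27 | 4-methoxybenzoyl chloride | COc1ccc(cc1)C(Cl)=O | starting material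
28 | (1R,3aR,5R,6R,8aS)-6,8a-dihydroxy-3a,6-dimethyl-1-(propan-2-yl)decahydroazulen-5-yl 4-methoxybenzoate (CNP0244624.1) | COc1ccc(C(=O)O[C@@H]2C[C@@]3(C)CC[C@H](C(C)C)[C@@]3(O)CC[C@@]2(C)O)cc1 | target

Total step count: 18. Longest linear sequence: 18 steps (1 to 28); 9, 14 and 27 are purchased.

## Least certain steps

Step 10 (key step). The alkoxy radical may fragment along C2–C3, giving the tertiary C3 radical and a ring-opened cyclopentanone, instead of along C2–C8. The C1 radical may also be reduced by the stannane before it cyclises. Fallback: a radical-stabilising group on C8 is used to direct the fragmentation. Setting out from 13, sulfenylation (LiN(iPr)2, then PhSSPh) gives 2-isopropyl-5-methyl-7-(phenylsulfanyl)-1-(triethylsilyloxy)bicyclo[3.2.0]heptan-6-one F1. Alkylation of its stabilised enolate (NaH, DMF, 14) gives the 7-(3-chloro-2-methylpropyl)-7-(phenylsulfanyl) ketone F2, and NaI in butan-2-one gives the corresponding iodide F3. Under the conditions of step 10, scission toward the sulfur-stabilised C8 radical should now dominate and give 6-isopropyl-3,10-dimethyl-8-(phenylsulfanyl)-7-(triethylsilyloxy)bicyclo[5.3.0]decan-2-one F4. Raney nickel in acetone–EtOH removes the sulfur and returns to the route at 18.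

Step 8. The β-branched bromide may react too slowly with the cyclobutanone enolate, so that self-condensation of the enolate or β-elimination of the silyloxy group takes over. Fallback: the chain is introduced with a reactive allylic halide and the iodide is made by hydroboration. Setting out from 13, alkylation with 3-iodo-2-methylpropene (LiN(iPr)2, THF, −78 °C) gives 2-isopropyl-5-methyl-7-(2-methylallyl)-1-(triethylsilyloxy)bicyclo[3.2.0]heptan-6-one F5. Excess BH3·THF followed by NaOH/H2O2 reduces the ketone and hydroborates the alkene, giving 7-(3-hydroxy-2-methylpropyl)-2-isopropyl-5-methyl-1-(triethylsilyloxy)bicyclo[3.2.0]heptan-6-ol F6. Selective iodination of the primary hydroxyl (I2, PPh3, imidazole) gives 7-(3-iodo-2-methylpropyl)-2-isopropyl-5-methyl-1-(triethylsilyloxy)bicyclo[3.2.0]heptan-6-ol F7, and Dess–Martin oxidation of the cyclobutanol returns to the route at 17.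

Step 16. If the vanadium alkoxide at C7 cannot reach the C1=C10 alkene, oxygen is delivered from the α-face; the C7 hydroxyl would then open that epoxide across the ring, in step 16 or under the acid of step 17. Fallback: the diol is made by osmylation and C1 is inverted through the ketone, which also bypasses step 17. Setting out from 23, OsO4 (cat.) with N-methylmorpholine N-oxide should add anti to the silyloxy and angular methyl groups and give the 1α,10α-diol 6-isopropyl-3,10-dimethyl-7-(triethylsilyloxy)bicyclo[5.3.0]decane-1,10-diol F8. Dess–Martin oxidation of the secondary hydroxyl gives 10α-hydroxy-6-isopropyl-3,10-dimethyl-7-(triethylsilyloxy)bicyclo[5.3.0]decan-1-one F9. Chelation-controlled reduction with Zn(BH4)2, with hydride entering anti to the C10 methyl group, gives the 1β,10α-diol 7-triethylsilyl ether F10. Bu4NF then returns to the route at 26.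

Step 14. Hydride may be delivered to C10 instead of C2, moving the alkene to C1=C2, or LiBHEt3 may simply cleave the acetate back to 21 before palladium ionises it. Fallback: the allylic oxygen is removed by dissolving-metal reduction, where protonation of the allyl anion at its less substituted end keeps the trisubstituted alkene. Setting out from 21, BuLi and ClP(O)(NMe2)2 give 6-isopropyl-3,10-dimethyl-7-(triethylsilyloxy)bicyclo[5.3.0]dec-1(10)-en-2-yl N,N,N',N'-tetramethylphosphorodiamidate F11; Li in EtNH2/THF with tBuOH returns to the route at 23.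

Step 4. The peracid may epoxidise the alkene, over-oxidise the enol formate once formed, or give the acid by hydrogen migration. Fallback: the formyl carbon is removed by ozonolysis and the regiodefined enol ether is made by 1,4-hydrosilylation. Setting out from 5, Et3SiOTf/Et3N gives (R)-triethyl[(5-isopropyl-2-methylcyclopent-2-en-1-ylidene)methoxy]silane F12. Ozonolysis of its electron-rich enol ether bond (1 equiv O3, −78 °C, then Me2S) gives (R)-5-isopropyl-2-methylcyclopent-2-en-1-one F13. Hydrosilylation with Et3SiH and RhCl(PPh3)3 (cat.) under neutral conditions, so that the now enolisable C5 does not epimerise, returns to the route at 8.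

## Further compounds

F1 | step 10 | 2-isopropyl-5-methyl-7-(phenylsulfanyl)-1-(triethylsilyloxy)bicyclo[3.2.0]heptan-6-one | c3ccccc3SC1C(=O)[C@@]2(C)CC[C@H](C(C)C)[C@@]12O[Si](CC)(CC)CC
F2 | step 10 | 7-(3-chloro-2-methylpropyl)-2-isopropyl-5-methyl-7-(phenylsulfanyl)-1-(triethylsilyloxy)bicyclo[3.2.0]heptan-6-one | ClCC(C)CC1(Sc3ccccc3)C(=O)[C@@]2(C)CC[C@H](C(C)C)[C@@]12O[Si](CC)(CC)CC
F3 | step 10 | 7-(3-iodo-2-methylpropyl)-2-isopropyl-5-methyl-7-(phenylsulfanyl)-1-(triethylsilyloxy)bicyclo[3.2.0]heptan-6-one | ICC(C)CC1(Sc3ccccc3)C(=O)[C@@]2(C)CC[C@H](C(C)C)[C@@]12O[Si](CC)(CC)CC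
F4 | step 10 | 6-isopropyl-3,10-dimethyl-8-(phenylsulfanyl)-7-(triethylsilyloxy)bicyclo[5.3.0]decan-2-one | CC1CC(=O)[C@@]2(C)CC[C@H](C(C)C)[C@@]2(O[Si](CC)(CC)CC)C(Sc3ccccc3)C1
F5 | step 8 | 2-isopropyl-5-methyl-7-(2-methylallyl)-1-(triethylsilyloxy)bicyclo[3.2.0]heptan-6-one | C=C(C)CC1C(=O)[C@@]2(C)CC[C@H](C(C)C)[C@@]12O[Si](CC)(CC)CC
F6 | step 8 | 7-(3-hydroxy-2-methylpropyl)-2-isopropyl-5-methyl-1-(triethylsilyloxy)bicyclo[3.2.0]heptan-6-ol | OCC(C)CC1C(O)[C@@]2(C)CC[C@H](C(C)C)[C@@]12O[Si](CC)(CC)CC
F7 | step 8 | 7-(3-iodo-2-methylpropyl)-2-isopropyl-5-methyl-1-(triethylsilyloxy)bicyclo[3.2.0]heptan-6-ol | ICC(C)CC1C(O)[C@@]2(C)CC[C@H](C(C)C)[C@@]12O[Si](CC)(CC)CC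
F8 | step 16 | 1α,10α-dihydroxy compound: 6-isopropyl-3,10-dimethyl-7-(triethylsilyloxy)bicyclo[5.3.0]decane-1,10-diol | O[C@H]1C[C@@]2(C)CC[C@H](C(C)C)[C@@]2(O[Si](CC)(CC)CC)CC[C@@]1(C)O
F9 | step 16 | 10α-hydroxy-6-isopropyl-3,10-dimethyl-7-(triethylsilyloxy)bicyclo[5.3.0]decan-1-one | O=C1C[C@@]2(C)CC[C@H](C(C)C)[C@@]2(O[Si](CC)(CC)CC)CC[C@@]1(C)O
F10 | step 16 | 1β,10α-dihydroxy compound: 7-triethylsilyl ether of 26 | O[C@@H]1C[C@@]2(C)CC[C@H](C(C)C)[C@@]2(O[Si](CC)(CC)CC)CC[C@@]1(C)O
F11 | step 14 | 6-isopropyl-3,10-dimethyl-7-(triethylsilyloxy)bicyclo[5.3.0]dec-1(10)-en-2-yl N,N,N',N'-tetramethylphosphorodiamidate | CC1=CC(OP(=O)(N(C)C)N(C)C)[C@@]2(C)CC[C@H](C(C)C)[C@@]2(O[Si](CC)(CC)CC)CC1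
F12 | step 4 | (R)-triethyl[(5-isopropyl-2-methylcyclopent-2-en-1-ylidene)methoxy]silane | CC[Si](CC)(CC)OC=C1C(C)=CC[C@@H]1C(C)C
F13 | step 4 | (R)-5-isopropyl-2-methylcyclopent-2-en-1-one | O=C1C(C)=CC[C@@H]1C(C)C
A1 | alternative 1 | 2-methyl-2-(4-methylpent-3-en-1-yl)cycloheptane-1,3-dione | CC(C)=CCCC1(C)C(=O)CCCCC1=O
A2 | alternative 1 | cis-fused hydroxy ketone with C6 isopropenyl and C2 carbonyl | O=C1[C@@]2(C)CC[C@H](C(C)=C)[C@@]2(O)CCCC1
A3 | alternative 2 | 2-(3-diazo-2-oxobutyl)-5-isopropyl-2-methylcyclopentanone | CC(=[N+]=[N-])C(=O)C[C@@]1(C)CC[C@H](C(C)C)C1=O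
A4 | alternative 2 | ethynyl p-tolyl sulfone | C#CS(=O)(=O)c1ccc(C)cc1
A5 | alternative 2 | C7–O–C10 bridged cycloheptenone with C1 ketone and C9 sulfonyl | O=C1C[C@@]2(C)CC[C@H](C(C)C)[C@]23O[C@@]1(C)C(S(=O)(=O)c4ccc(C)cc4)=C3
A6 | alternative 3 | 6-isopropyl-3,10-dimethylcyclodec-2-ene-1,7-dione | CC1CCC(=O)[C@@H](C(C)C)CCC(C)=CC1=O
A7 | alternative 3 | cis-fused hydroxy ketone with C1 carbonyl and C10 methyl | O=C1C[C@@]2(C)CC[C@H](C(C)C)[C@@]2(O)CCC1C
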